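**Retrosynthetic overview**

1. Feature: in the oxepene ring (O1, C2, C3, C4, C5, C5a, C9a) the unit O1–C2(CH2Br)–C3(CH3)=C4 is the C=C of a trans-fused dihydropyran enol ether with one extra carbon (C3) pushed into it; that carbon is brought in as CBr2.
2. 21 ⇐ 20 (Appel) ⇐ 18 (hydroboration fixes C2) ⇐ 17 (methylenation) ⇐ 15 (oxidation at C2) ⇐ 14 (Negishi methyl at C3).
3. 14 ⇐ 11 + methanol 12: cleavage of the cyclopropane bond shared with the pyran enlarges it to the oxepene; 11 ⇐ 9 + bromoform 10.
4. 9 ⇐ 7 ⇐ 6 (reduction, dehydration) ⇐ 5 (resolution) ⇐ 4 (bromonium bicyclisation closes the cyclohexane C5a–C9a and the oxygen ring together) ⇐ 1 + 2.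
5. Ring order: cyclohexane and δ-lactone (step 2), cyclopropane (step 6), oxepene by ring enlargement (step 7).

Key step: step 7

Remark: the target SMILES is read as (2R,5aS,7S,9aS), with trans ring fusion (H-5a anti to the C9a methyl), equatorial Br at C7 syn to that methyl, and the C2 bromomethyl group syn to the C9a methyl across O1.
Remark: chromene numbering (O1, C2 … C8a) is used up to compound 11 and 1-benzoxepine numbering (O1, C2 … C9a) from compound 13 on.
Remark: racemic 5 is written in SMILES as the 1:1 pair of enantiomers; the enantiomer carried on after step 3 is to be assigned by anomalous-dispersion X-ray analysis (bromine as heavy atom).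

**Route**

Step 1
Reactants: 1 geranyl bromide; 2 tert-butyl acetate
Product: 4 tert-butyl (4E)-5,9-dimethyldeca-4,8-dienoate, via lithium enolate 3 (not isolated)
Conditions: LDA, THF, −78 °C; then 1, −78 → 0 °C
Reagents that add atoms: none
Why: SN2 alkylation of a lithium ester enolate by a primary allylic bromide is reliable, the tert-butyl ester suppresses Claisen self-condensation, the (E)-alkene of the geranyl unit is untouched, and no stereocentre is formed.

Step 2
Reactants: 4 tert-butyl (4E)-5,9-dimethyldeca-4,8-dienoate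
Product: 5 racemic (4aS*,6S*,8aS*)-6-bromo-5,5,8a-trimethyloctahydro-2H-chromen-2-one
Conditions: BDSB (1.1 equiv), MeNO2, −25 °C; aq. Na2SO3/NaHCO3
Reagents that add atoms: bromodiethylsulfonium bromopentachloroantimonate (BDSB), CC[S+](Br)CC.Cl[Sb-](Cl)(Cl)(Cl)(Cl)Br
Why: Bromonium-initiated cation–olefin bicyclisation with an oxygen terminator, a known use of this reagent, in which Br+ is taken up at the terminal isopropylidene, the (E)-4,5-alkene adds through a chair–chair transition state and the ester carbonyl oxygen closes the δ-lactone with loss of isobutene, so that anti addition across both alkenes sets equatorial Br at C6, axial H at C4a and axial methyl with equatorial oxygen at C8a (trans fusion) in relative terms, the product being racemic.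

Step 3
Reactants: 5 racemic (4aS*,6S*,8aS*)-6-bromo-5,5,8a-trimethyloctahydro-2H-chromen-2-one
Product: 6 (4aS,6S,8aS)-6-bromo-5,5,8a-trimethyloctahydro-2H-chromen-2-one
Conditions: preparative SFC, amylose tris(3,5-dimethylphenylcarbamate) phase, CO2/MeOH; recrystallisation
Reagents that add atoms: none
Why: Resolution of a racemate by preparative chromatography on a chiral stationary phase is routine for compact rigid lactones, it fixes the absolute configuration of C4a, C6 and C8a, and these three centres are then carried unchanged to the target.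

Step 4
Reactants: 6 (4aS,6S,8aS)-6-bromo-5,5,8a-trimethyloctahydro-2H-chromen-2-one
Product: 7 (2RS,4aS,6S,8aS)-6-bromo-5,5,8a-trimethyloctahydro-2H-chromen-2-ol
Conditions: DIBAL-H, CH2Cl2, −78 °C; Rochelle salt
Reagents that add atoms: none
Why: Partial reduction of a δ-lactone with DIBAL-H at low temperature stops at the aluminium hemiacetal and gives the six-membered lactol, whose anomeric centre is uncontrolled and irrelevant, while the equatorial neopentyl bromide is inert.

Step 5
Reactants: 7 (2RS,4aS,6S,8aS)-6-bromo-5,5,8a-trimethyloctahydro-2H-chromen-2-ol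
Product: 9 (4aS,6S,8aS)-6-bromo-5,5,8a-trimethyl-4a,5,6,7,8,8a-hexahydro-4H-chromene, via anomeric mesylate 8 (not isolated)
Conditions: MsCl, Et3N, CH2Cl2, 0 °C → reflux
Reagents that add atoms: methanesulfonyl chloride, CS(=O)(=O)Cl (its atoms are in 8 only)
Why: Dehydration of a 2-deoxy lactol to the cyclic enol ether (glycal-type elimination) proceeds through the anomeric mesylate, which ionises with oxygen assistance and loses the C3 proton to triethylamine, removing the anomeric centre without touching the others.

Step 6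
Reactants: 9 (4aS,6S,8aS)-6-bromo-5,5,8a-trimethyl-4a,5,6,7,8,8a-hexahydro-4H-chromene; 10 bromoform
Product: 11 (4aS,6S,8aS)-6-bromo-2,3-(dibromomethano)-5,5,8a-trimethyloctahydro-2H-chromene (cyclopropane cis-fused at C2–C3 on the face anti to the C8a methyl)
Conditions: KOtBu, pentane, −20 → 0 °C; crude product used directly
Reagents that add atoms: none
Why: Doering–Hoffmann dibromocarbene [2+1] cycloaddition to an electron-rich cis-disubstituted enol ether is fast and stereospecifically cis, the carbene should enter anti to the axial C8a methyl (both new cyclopropane centres are erased in step 7, so either face would serve), and the equatorial C6 bromide has no anti-periplanar hydrogen for E2 with the base.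

Step 7
Reactants: 11 (4aS,6S,8aS)-6-bromo-2,3-(dibromomethano)-5,5,8a-trimethyloctahydro-2H-chromene; 12 methanol
Product: 14 (2RS,5aS,7S,9aS)-3,7-dibromo-2-methoxy-6,6,9a-trimethyl-2,5,5a,6,7,8,9,9a-octahydro-1-benzoxepine, via oxepinium ion 13 (not isolated)
Conditions: AgOAc, NaOAc, MeOH, 60 °C, dark
Reagents that add atoms: none
Why: Silver-assisted departure of the endo bromide (the one lying over the pyran ring) is concerted with disrotatory two-electron opening of the cyclopropane, in which the C–O and C–CH2 ring bonds turn inward, the bond between the former C2 and C3 breaks and the cis alkoxy-allyl cation 13 forms, which methanol then captures at the carbon next to oxygen to give acetal 14. The closest known reaction is the silver- or base-promoted ring expansion of gem-dihalocyclopropanated glycals and of dihalocarbene adducts of dihydropyran to 2-alkoxy-3-halo-oxepenes. The oxepene ring is not closed by a cyclisation but arises by ring enlargement, the six-membered ether becoming seven-membered when the shared cyclopropane bond is cleaved, so that cyclopropane strain drives it and the trans fusion is not disturbed. The only new stereocentre is the acetal carbon C2, which is not controlled (both anomers) and is erased in step 9. The step needs cleavage of the ring-fusion bond and not of an exocyclic one, capture at C2 and not at C4, and ionisation at the cyclopropane in preference to C7–Br: the fused ring allows only the inward disrotation that goes with loss of the endo bromide, the ring oxygen localises the charge at C2, and the unstrained neopentyl secondary bromide has neither strain release nor oxygen assistance, while NaOAc buffers the acid so that the acetal and the tertiary ether survive.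

Step 8
Reactants: 14 (2RS,5aS,7S,9aS)-3,7-dibromo-2-methoxy-6,6,9a-trimethyl-2,5,5a,6,7,8,9,9a-octahydro-1-benzoxepine
Product: 15 (2RS,5aS,7S,9aS)-7-bromo-2-methoxy-3,6,6,9a-tetramethyl-2,5,5a,6,7,8,9,9a-octahydro-1-benzoxepine
Conditions: MeZnCl, Pd(PPh3)4 (5 mol%), THF, 50 °C
Reagents that add atoms: methylzinc chloride, C[Zn]Cl
Why: Negishi cross-coupling, in which Pd(0)/PPh3 inserts only into the sp2 C–Br bond because unactivated secondary alkyl bromides do not add oxidatively to this catalyst and the vinylpalladium cannot β-eliminate the ring-bound methoxy neighbour, so the C3 methyl is installed without touching any stereocentre.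

Step 9
Reactants: 15 (2RS,5aS,7S,9aS)-7-bromo-2-methoxy-3,6,6,9a-tetramethyl-2,5,5a,6,7,8,9,9a-octahydro-1-benzoxepine
Product: 17 (5aS,7S,9aS)-7-bromo-3,6,6,9a-tetramethyl-5a,6,7,8,9,9a-hexahydro-1-benzoxepin-2(5H)-one, via lactol 16 (not isolated)
Conditions: Jones reagent (CrO3, H2SO4, H2O), acetone, 0 °C
Reagents that add atoms: water, O
Why: Jones oxidation of a cyclic allylic methyl acetal directly to the α,β-unsaturated lactone, as known for 2-alkoxy-dihydropyrans, works because acid hydrolysis gives lactol 16 and chromium(VI) oxidises it as it forms, which leaves the open-chain (Z)-hydroxy-enal little time to isomerise and removes the anomeric centre without affecting the others.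

Step 10
Reactants: 17 (5aS,7S,9aS)-7-bromo-3,6,6,9a-tetramethyl-5a,6,7,8,9,9a-hexahydro-1-benzoxepin-2(5H)-one
Product: 18 (5aS,7S,9aS)-7-bromo-3,6,6,9a-tetramethyl-2-methylidene-2,5,5a,6,7,8,9,9a-octahydro-1-benzoxepine
Conditions: Cp2TiMe2, toluene, 70 °C, dark; filtration through basic alumina, used at once
Reagents that add atoms: dimethyltitanocene, [CH3-].[CH3-].[Ti+4].[cH-]1cccc1.[cH-]1cccc1
Why: Petasis methylenation, through thermally generated Cp2Ti=CH2, converts lactones including conjugated and hindered ones into exocyclic enol ethers without acid or enolisation, here giving the 2-alkoxy-1,3-diene with no new stereocentre.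

Step 11
Reactants: 18 (5aS,7S,9aS)-7-bromo-3,6,6,9a-tetramethyl-2-methylidene-2,5,5a,6,7,8,9,9a-octahydro-1-benzoxepine
Product: 20 [(2R,5aS,7S,9aS)-7-bromo-3,6,6,9a-tetramethyl-2,5,5a,6,7,8,9,9a-octahydro-1-benzoxepin-2-yl]methanol, via alkylborane 19 (not isolated)
Conditions: 9-BBN, THF, 0 °C → rt; then NaOH, H2O2, 0 °C
Reagents that add atoms: 9-borabicyclo[3.3.1]nonane, B1C2CCCC1CCC2 (its atoms are in 19 only); hydrogen peroxide, OO
Why: Hydroboration–oxidation of an exocyclic enol ether, the usual way from a methylenated lactone to a 2-hydroxymethyl cyclic ether, places boron on the terminal carbon of the 1,1-disubstituted double bond only and delivers hydrogen to C2 from the ring face anti to the pseudo-axial C9a methyl, which shields the other face across O1, so the CH2OH group ends up syn to that methyl, that is (2R).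

Step 12
Reactants: 20 [(2R,5aS,7S,9aS)-7-bromo-3,6,6,9a-tetramethyl-2,5,5a,6,7,8,9,9a-octahydro-1-benzoxepin-2-yl]methanol
Product: 21 Palisadin B, (2R,5aS,7S,9aS)-7-bromo-2-(bromomethyl)-3,6,6,9a-tetramethyl-2,5,5a,6,7,8,9,9a-octahydro-1-benzoxepine
Conditions: CBr4, PPh3, CH2Cl2, 0 °C → rt
Reagents that add atoms: carbon tetrabromide, BrC(Br)(Br)Br
Why: Appel reaction, in which bromide displaces the alkoxyphosphonium group by SN2 at the primary carbon under neutral conditions, leaves C2, the trisubstituted alkene and the C7 bromide untouched.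

**Compound list**

1 | geranyl bromide, (2E)-1-bromo-3,7-dimethylocta-2,6-diene | CC(C)=CCC/C(C)=C/CBr | starting material
2 | tert-butyl acetate | CC(=O)OC(C)(C)C | starting material
3 | lithium enolate of tert-butyl acetate | C=C([O-])OC(C)(C)C.[Li+] | intermediate (not isolated)
4 | tert-butyl (4E)-5,9-dimethyldeca-4,8-dienoate | CC(C)=CCC/C(C)=C/CCC(=O)OC(C)(C)C | intermediate
5 | racemic (4aS*,6S*,8aS*)-6-bromo-5,5,8a-trimethyloctahydro-2H-chromen-2-one | O=C1CC[C@H]2C(C)(C)[C@@H](Br)CC[C@]2(C)O1.O=C1CC[C@@H]2C(C)(C)[C@H](Br)CC[C@@]2(C)O1 | intermediate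
6 | (4aS,6S,8aS)-6-bromo-5,5,8a-trimethyloctahydro-2H-chromen-2-one | O=C1CC[C@H]2C(C)(C)[C@@H](Br)CC[C@]2(C)O1 | intermediate
7 | (2RS,4aS,6S,8aS)-6-bromo-5,5,8a-trimethyloctahydro-2H-chromen-2-ol | OC1CC[C@H]2C(C)(C)[C@@H](Br)CC[C@]2(C)O1 | intermediate
8 | (2RS,4aS,6S,8aS)-6-bromo-5,5,8a-trimethyloctahydro-2H-chromen-2-yl methanesulfonate | CS(=O)(=O)OC1CC[C@H]2C(C)(C)[C@@H](Br)CC[C@]2(C)O1 | intermediate (not isolated)
9 | (4aS,6S,8aS)-6-bromo-5,5,8a-trimethyl-4a,5,6,7,8,8a-hexahydro-4H-chromene | C1=CC[C@H]2C(C)(C)[C@@H](Br)CC[C@]2(C)O1 | intermediate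
10 | bromoform | BrC(Br)Br | starting material
11 | (4aS,6S,8aS)-6-bromo-2,3-(dibromomethano)-5,5,8a-trimethyloctahydro-2H-chromene, cyclopropane anti to the C8a methyl | BrC1(Br)[C@@H]2C[C@H]3C(C)(C)[C@@H](Br)CC[C@]3(C)O[C@H]12 | intermediate
12 | methanol | CO | starting material
13 | (5aS,7S,9aS)-3,7-dibromo-6,6,9a-trimethyl-5,5a,6,7,8,9-hexahydro-1-benzoxepin-1-ium (alkoxy-allyl cation) | BrC1=CC[C@H]2C(C)(C)[C@@H](Br)CC[C@]2(C)[O+]=C1 | intermediate (not isolated)
14 | (2RS,5aS,7S,9aS)-3,7-dibromo-2-methoxy-6,6,9a-trimethyl-2,5,5a,6,7,8,9,9a-octahydro-1-benzoxepine | BrC1=CC[C@H]2C(C)(C)[C@@H](Br)CC[C@]2(C)OC1OC | intermediate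
15 | (2RS,5aS,7S,9aS)-7-bromo-2-methoxy-3,6,6,9a-tetramethyl-2,5,5a,6,7,8,9,9a-octahydro-1-benzoxepine | CC1=CC[C@H]2C(C)(C)[C@@H](Br)CC[C@]2(C)OC1OC | intermediate
16 | (2RS,5aS,7S,9aS)-7-bromo-3,6,6,9a-tetramethyl-2,5,5a,6,7,8,9,9a-octahydro-1-benzoxepin-2-ol | CC1=CC[C@H]2C(C)(C)[C@@H](Br)CC[C@]2(C)OC1O | intermediate (not isolated)
17 | (5aS,7S,9aS)-7-bromo-3,6,6,9a-tetramethyl-5a,6,7,8,9,9a-hexahydro-1-benzoxepin-2(5H)-one | CC1=CC[C@H]2C(C)(C)[C@@H](Br)CC[C@]2(C)OC1=O | intermediate
18 | (5aS,7S,9aS)-7-bromo-3,6,6,9a-tetramethyl-2-methylidene-2,5,5a,6,7,8,9,9a-octahydro-1-benzoxepine | CC1=CC[C@H]2C(C)(C)[C@@H](Br)CC[C@]2(C)OC1=C | intermediate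
19 | B-alkyl-9-BBN adduct of 18, boron on the exocyclic carbon, CH2B syn to the C9a methyl | CC1=CC[C@H]2C(C)(C)[C@@H](Br)CC[C@]2(C)O[C@H]1CB1C2CCCC1CCC2 | intermediate (not isolated)
20 | [(2R,5aS,7S,9aS)-7-bromo-3,6,6,9a-tetramethyl-2,5,5a,6,7,8,9,9a-octahydro-1-benzoxepin-2-yl]methanol | CC1=CC[C@H]2C(C)(C)[C@@H](Br)CC[C@]2(C)O[C@H]1CO | intermediate
21 | Palisadin B, (2R,5aS,7S,9aS)-7-bromo-2-(bromomethyl)-3,6,6,9a-tetramethyl-2,5,5a,6,7,8,9,9a-octahydro-1-benzoxepine | CC1=CC[C@H]2C(C)(C)[C@@H](Br)CC[C@]2(C)O[C@H]1CBr | target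

**Step count**

Total: 12 steps. Longest linear sequence: 12 steps (1 → 21).

**Steps most likely to fail**

Step 7. After ionisation, loss of a proton from C5 of cation 13 to a dienyl ether can compete with capture by methanol, silver can assist ionisation at C7 with a 1,2-shift, and 11 may open prematurely on handling. The fallback sets out from 11 and separates ring opening from capture. Heating 11 without silver in quinoline at about 120 °C should give, by thermal opening and loss of HBr, the dienyl ether (5aS,7S,9aS)-3,7-dibromo-6,6,9a-trimethyl-5a,6,7,8,9,9a-hexahydro-1-benzoxepine F1. Treatment of this with catalytic PPTS in methanol at 0 °C → rt should protonate the diene terminus C5 under equilibrating conditions, regenerate 13 and add methanol at C2. The route is rejoined at 14.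

Step 9. The seven-membered lactol 16 can open to the (Z)-hydroxy-enal, which may isomerise to the (E)-enal or be over-oxidised to the acid, so that the ring does not reclose. The fallback sets out from 15 and avoids a free lactol and chromium. Exchange of the methoxy group for hydroperoxide (H2O2, catalytic MoO3) should give the hydroperoxy acetal (2RS,5aS,7S,9aS)-7-bromo-2-hydroperoxy-3,6,6,9a-tetramethyl-2,5,5a,6,7,8,9,9a-octahydro-1-benzoxepine F2. Dehydration of this with Ac2O/pyridine (Kornblum–DeLaMare-type fragmentation, as used for 2-alkoxy-dihydropyrans) should give the lactone. The route is rejoined at 17.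

Step 11. Facial discrimination by the borane may be insufficient, and the acid-labile dienyl ether 18 may be lost by hydrolysis, isomerisation or β-alkoxy elimination of the borane. The fallback sets out from 17, replaces steps 10 and 11, and sets C2 by ionic reduction instead.
- Addition of (4-methoxybenzyloxy)methyllithium (from the tributylstannane and n-BuLi, THF, −78 °C) should give the hemiketal (2RS,5aS,7S,9aS)-7-bromo-2-[(4-methoxybenzyloxy)methyl]-3,6,6,9a-tetramethyl-2,5,5a,6,7,8,9,9a-octahydro-1-benzoxepin-2-ol F3.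
- Et3SiH/TMSOTf in CH2Cl2/MeCN at −78 °C should reduce it through the conjugated oxocarbenium ion, with hydride entering at C2 anti to the C9a methyl, to the ether (2R,5aS,7S,9aS)-7-bromo-2-[(4-methoxybenzyloxy)methyl]-3,6,6,9a-tetramethyl-2,5,5a,6,7,8,9,9a-octahydro-1-benzoxepine F4.
- DDQ in CH2Cl2/pH 7 buffer should remove the PMB group, and the route is rejoined at 20.

**Further compounds**

F1 | step 7 | (5aS,7S,9aS)-3,7-dibromo-6,6,9a-trimethyl-5a,6,7,8,9,9a-hexahydro-1-benzoxepine | BrC1C=C[C@H]2C(C)(C)[C@@H](Br)CC[C@]2(C)OC=1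
F2 | step 9 | (2RS,5aS,7S,9aS)-7-bromo-2-hydroperoxy-3,6,6,9a-tetramethyl-2,5,5a,6,7,8,9,9a-octahydro-1-benzoxepine | CC1=CC[C@H]2C(C)(C)[C@@H](Br)CC[C@]2(C)OC1OO
F3 | step 11 | (2RS,5aS,7S,9aS)-7-bromo-2-[(4-methoxybenzyloxy)methyl]-3,6,6,9a-tetramethyl-2,5,5a,6,7,8,9,9a-octahydro-1-benzoxepin-2-ol | CC1=CC[C@H]2C(C)(C)[C@@H](Br)CC[C@]2(C)OC1(O)COCc1ccc(OC)cc1
F4 | step 11 | (2R,5aS,7S,9aS)-7-bromo-2-[(4-methoxybenzyloxy)methyl]-3,6,6,9a-tetramethyl-2,5,5a,6,7,8,9,9a-octahydro-1-benzoxepine | CC1=CC[C@H]2C(C)(C)[C@@H](Br)CC[C@]2(C)O[C@H]1COCc1ccc(OC)cc1
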